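**Retrosynthetic overview**
1. The target is cut at the two ester C–O bonds to a cis-8,9-diol and tigloyl chloride; the C4 methyl comes from a cuprate addition to a C3=C4 enone and the C9 carbinol from a C9 ketone.
2. The C9–C10 bond is made by a carbene-catalysed intramolecular Stetter addition of a C9 aldehyde onto a 4-alkyl-4-methylcyclohexa-2,5-dienone; this selects one of the two enone arms and closes ring B as a cis-decalin.
3. The C7–C8 bond is made by a γ-selective, anti, Felkin allylchromium addition of an (E)-allylic bromide to (S)-glyceraldehyde acetonide, whose own carbinol carbon is later cut back to the C9 aldehyde.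
4. The dienone comes from p-cresol by oxidative para-allylation; the side chain is extended by cross-metathesis, allylic oxidation and bromination.
5. Feature used: ring A (C1, C2, C3, C4, C5, C10) is a cyclohexanone whose methyl-bearing quaternary C5 is para to the C2 carbonyl and whose fusion carbon C10 is β to it, i.e. a latent p-cresol. Ring A is therefore present from the start as the arene, and ring B is formed last.

Key step: step 8

Numbering: C1–C10 follow eremophilane numbering (ring A: C1, C2, C3, C4, C5, C10; ring B: C5, C6, C7, C8, C9, C10; methyl on C5, isopropenyl on C7).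

Assumption: the (5aS,10bR) antipode of the aminoindanol triazolium salt is taken as the one whose arm preference matches the substrate's own bias; if a test shows the opposite, the (5aR,10bS) antipode is used under the same conditions and the route is unchanged.

**Route**

Step 1
Reactants: 1 p-cresol; 2 allyltrimethylsilane
Product: 3 4-allyl-4-methylcyclohexa-2,5-dien-1-one
Conditions: PhI(OAc)2, (CF3)2CHOH/CH2Cl2, −40 → 0 °C
Reagents that add atoms: none
Why: Oxidative dearomatization by the trivalent iodine reagent in a fluorinated alcohol gives a phenoxenium-type species that the allylsilane captures at the methyl-bearing para carbon (oxidative Hosomi–Sakurai allylation), giving the achiral 4,4-disubstituted dienone.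

Step 2
Reactants: 3 4-allyl-4-methylcyclohexa-2,5-dien-1-one; 4 2-methyl-2-butene
Product: 5 4-methyl-4-(3-methylbut-2-en-1-yl)cyclohexa-2,5-dien-1-one
Conditions: second-generation Grubbs catalyst (H2IMes)(PCy3)Cl2Ru=CHPh (3 mol%), 2-methyl-2-butene (excess)/CH2Cl2, 40 °C
Reagents that add atoms: none
Why: Olefin cross-metathesis of the terminal alkene with excess 2-methyl-2-butene should turn the allyl into a prenyl group, the electron-poor ring alkenes being inert to the ruthenium carbene.

Step 3
Reactants: 5 4-methyl-4-(3-methylbut-2-en-1-yl)cyclohexa-2,5-dien-1-one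
Product: 6 4-[(2E)-4-hydroxy-3-methylbut-2-en-1-yl]-4-methylcyclohexa-2,5-dien-1-one
Conditions: SeO2 (0.3 equiv), t-BuOOH, CH2Cl2, 0 °C → rt
Reagents that add atoms: selenium dioxide O=[Se]=O; tert-butyl hydroperoxide CC(C)(C)OO (terminal oxidant)
Why: Riley-type allylic oxidation (ene reaction, then [2,3]-sigmatropic shift) hydroxylates the (E)-methyl group of a trisubstituted alkene, and the dienone has no enolizable α-hydrogen to compete.

Step 4
Reactants: 6 4-[(2E)-4-hydroxy-3-methylbut-2-en-1-yl]-4-methylcyclohexa-2,5-dien-1-one
Product: 7 4-[(2E)-4-bromo-3-methylbut-2-en-1-yl]-4-methylcyclohexa-2,5-dien-1-one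
Conditions: CBr4, PPh3, CH2Cl2, 0 °C
Reagents that add atoms: carbon tetrabromide BrC(Br)(Br)Br
Why: The Appel reaction converts the primary allylic alcohol to the bromide by SN2 displacement of the oxyphosphonium group, keeping the (E) geometry.

Step 5
Reactants: 7 4-[(2E)-4-bromo-3-methylbut-2-en-1-yl]-4-methylcyclohexa-2,5-dien-1-one; 8 (S)-2,3-O-isopropylideneglyceraldehyde
Product: 10 (7R,8R)-homoallylic alcohol bearing the (4S)-dioxolane, via allylchromium dichloride 9 (not isolated)
Conditions: CrCl2 (3 equiv), THF, 0 °C → rt; 7 added slowly to CrCl2 and 8 (1.5 equiv)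
Reagents that add atoms: none
Why: In this Nozaki–Hiyama allylation the allylchromium species reacts at its γ carbon through a chair transition state with the aldehyde residue and the γ-CH2 group equatorial (anti C7/C8) and on the Felkin–Anh face of the α-alkoxy aldehyde (anti C8/dioxolane oxygen), while divalent chromium and the allylmetal leave the dienone carbonyl alone.

Step 6
Reactants: 10 (7R,8R)-homoallylic alcohol bearing the (4S)-dioxolane
Product: 11 8-O-tert-butyldimethylsilyl ether of 10
Conditions: TBSOTf, 2,6-lutidine, CH2Cl2, −78 → 0 °C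
Reagents that add atoms: tert-butyldimethylsilyl triflate CC(C)(C)[Si](C)(C)OS(=O)(=O)C(F)(F)F
Why: A silyl triflate with a hindered pyridine base silylates the crowded secondary alcohol, and a silyloxy group is chosen because it is a poor leaving group next to the later acyl-anion carbon.

Step 7
Reactants: 11 8-O-tert-butyldimethylsilyl ether of 10
Product: 13 (2R,3R)-2-(tert-butyldimethylsilyloxy)-4-methyl-3-[(1-methyl-4-oxocyclohexa-2,5-dien-1-yl)methyl]pent-4-enal, via diol 12 (not isolated)
Conditions: H5IO6, EtOAc, 0 °C → rt
Reagents that add atoms: none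
Why: Periodic acid hydrolyses the terminal acetonide and cleaves the freed 1,2-diol in the same flask (Malaprade glycol fission), removing the auxiliary stereocentre and leaving the secondary silyl ether and the C8 configuration untouched.

Step 8
Reactants: 13 (2R,3R)-2-(tert-butyldimethylsilyloxy)-4-methyl-3-[(1-methyl-4-oxocyclohexa-2,5-dien-1-yl)methyl]pent-4-enal
Product: 14 (5R,7R,8R,10S)-cis-fused decalin-3-ene-2,9-dione with 8-OTBS
Conditions: (5aS,10bR)-2-(pentafluorophenyl)-5a,10b-dihydro-4H,6H-indeno[2,1-b][1,2,4]triazolo[4,3-d][1,4]oxazin-2-ium tetrafluoroborate (20 mol%), KN(SiMe3)2 (18 mol%), toluene, 23 °C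
Reagents that add atoms: none
Why: The free triazolylidene adds to the C9 aldehyde and proton transfer gives the Breslow intermediate, whose nucleophilic C9 adds to C10, the β carbon of one enone arm, after which protonation of the dienolate at C1 and loss of the carbene release the C9 ketone. The closest known reaction type is the triazolium-catalysed intramolecular Stetter desymmetrization of 4,4-disubstituted cyclohexadienones that carry an α-oxygenated aldehyde tether. Ring B (C5, C6, C7, C8, C9, C10) closes in the 6-exo-trig mode. C5 and C10 become stereocentres in the same event: the tether starts at C5, so C9 can reach C10 only on the face bearing C6 and the fusion is necessarily cis, while their configuration relative to C7 and C8 follows from which arm reacts. The selectivity needed is the choice between the two diastereotopic arms: perpendicular approach to the flat dienone allows one chair per arm, and only for the arm leading to 14 do the C7 isopropenyl, C8 silyloxy and C5 methyl groups all sit equatorial (the other arm would force the C7 and C8 groups axial), a bias that the matched triazolium antipode reinforces. Side paths are held back because the dienone is a doubly activated, non-enolizable acceptor, silyloxide is a poor leaving group from the Breslow intermediate, and the base is kept just below the triazolium loading so that C8 and C10 are not epimerised.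

Step 9
Reactants: 14 (5R,7R,8R,10S)-cis-fused decalin-3-ene-2,9-dione with 8-OTBS
Product: 15 (5R,7R,8R,9S,10S)-9-hydroxy-3-en-2-one with 8-OTBS
Conditions: NaBH4, MeOH/CH2Cl2, −78 °C
Reagents that add atoms: none
Why: Borohydride should reduce the saturated, α-oxygenated C9 ketone faster than the conjugated C2 ketone at low temperature; the concave face of C9 is screened by C4 of ring A (axial on ring B), so hydride enters from the convex face and gives the axial (9S) alcohol cis to O8.

Step 10
Reactants: 15 (5R,7R,8R,9S,10S)-9-hydroxy-3-en-2-one with 8-OTBS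
Product: 16 9-O-triethylsilyl ether of 15
Conditions: Et3SiOTf, 2,6-lutidine, CH2Cl2, −78 °C
Reagents that add atoms: triethylsilyl triflate CC[Si](CC)(CC)OS(=O)(=O)C(F)(F)F
Why: Silylation caps the axial C9 hydroxyl, which lies 1,3-diaxial to C4 and could otherwise add as an alkoxide to the enone (oxa-Michael) under the cuprate conditions; the silyl ether also adds bulk on the concave face of C4.

Step 11
Reactants: 16 9-O-triethylsilyl ether of 15
Product: 18 (4S,5R,7R,8R,9S,10S)-4-methyl decalin-2-one with 8-OTBS and 9-OTES, via trimethylsilyl enol ether 17 (not isolated)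
Conditions: Me2CuLi (from CuI and MeLi, 3 equiv), Me3SiCl, THF/Et2O, −78 → −40 °C; then aq NH4Cl/NH3; 10% aq citric acid, THF, 0 °C
Reagents that add atoms: lithium dimethylcuprate [Li+].C[Cu-]C (from methyllithium [Li]C and CuI)
Why: In this chlorosilane-accelerated Gilman conjugate addition to the C3=C4 enone the concave face of C4 is covered by ring B and the C9 silyloxy group, so the methyl group should enter on the convex face, syn to the C5 methyl, setting (4S); the silyl enol ether is hydrolysed on work-up.

Step 12
Reactants: 18 (4S,5R,7R,8R,9S,10S)-4-methyl decalin-2-one with 8-OTBS and 9-OTES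
Product: 19 (4S,5R,7R,8R,9S,10S)-8,9-dihydroxy-4,5-dimethyl-7-isopropenyl-cis-decalin-2-one
Conditions: HF·pyridine, pyridine, THF, 0 °C → rt
Reagents that add atoms: none
Why: Buffered fluoride cleaves both silyl ethers and should leave the ketone, the isopropenyl group and all stereocentres untouched.

Step 13
Reactants: 20 tiglic acid
Product: 21 tigloyl chloride
Conditions: (COCl)2, DMF (cat.), CH2Cl2, 0 °C → rt; concentrated and used crude
Reagents that add atoms: oxalyl chloride O=C(Cl)C(=O)Cl
Why: This is the standard Vilsmeier-catalysed conversion of a carboxylic acid to its chloride, and the thermodynamically preferred (E) geometry is kept.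

Step 14
Reactants: 19 (4S,5R,7R,8R,9S,10S)-8,9-dihydroxy-4,5-dimethyl-7-isopropenyl-cis-decalin-2-one; 21 tigloyl chloride
Product: 23 target CNP0249036.2 (8,9-di-O-tiglate), via 8-monotiglate 22 (not isolated)
Conditions: 21 (6 equiv), DMAP, pyridine, CH2Cl2, 0 → 40 °C
Reagents that add atoms: none
Why: DMAP-catalysed acylation through the N-acylpyridinium salt should esterify the equatorial C8 hydroxyl first and then, with excess reagent and warming, the hindered axial C9 hydroxyl; pyridine in place of a trialkylamine avoids vinylketene formation and deconjugation of the tigloyl unit.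

**Compound list**
1 | p-cresol | Cc1ccc(O)cc1 | starting material
2 | allyltrimethylsilane | C=CC[Si](C)(C)C | starting material
3 | 4-allyl-4-methylcyclohexa-2,5-dien-1-one | C=CCC1(C)C=CC(=O)C=C1 | intermediate
4 | 2-methyl-2-butene | CC=C(C)C | starting material
5 | 4-methyl-4-(3-methylbut-2-en-1-yl)cyclohexa-2,5-dien-1-one | CC(C)=CCC1(C)C=CC(=O)C=C1 | intermediate
6 | 4-[(2E)-4-hydroxy-3-methylbut-2-en-1-yl]-4-methylcyclohexa-2,5-dien-1-one | OC/C(C)=C/CC1(C)C=CC(=O)C=C1 | intermediate
7 | 4-[(2E)-4-bromo-3-methylbut-2-en-1-yl]-4-methylcyclohexa-2,5-dien-1-one | BrC/C(C)=C/CC1(C)C=CC(=O)C=C1 | intermediate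
8 | (S)-2,3-O-isopropylideneglyceraldehyde, (4S)-2,2-dimethyl-1,3-dioxolane-4-carbaldehyde | O=C[C@@H]1COC(C)(C)O1 | starting material
9 | allylchromium dichloride derived from 7 (trivalent chromium, σ-bound at the former CH2Br carbon) | Cl[Cr](Cl)C/C(C)=C/CC1(C)C=CC(=O)C=C1 | intermediate (not isolated)
10 | 4-[(2R,3R)-3-[(4S)-2,2-dimethyl-1,3-dioxolan-4-yl]-3-hydroxy-2-(prop-1-en-2-yl)propyl]-4-methylcyclohexa-2,5-dien-1-one (C7 R, C8 R) | C=C(C)[C@@H](CC1(C)C=CC(=O)C=C1)[C@@H](O)[C@@H]1COC(C)(C)O1 | intermediate
11 | 8-O-tert-butyldimethylsilyl ether of 10 | C=C(C)[C@@H](CC1(C)C=CC(=O)C=C1)[C@@H](O[Si](C)(C)C(C)(C)C)[C@@H]1COC(C)(C)O1 | intermediate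
12 | 4-[(2R,3R,4S)-3-(tert-butyldimethylsilyloxy)-4,5-dihydroxy-2-(prop-1-en-2-yl)pentyl]-4-methylcyclohexa-2,5-dien-1-one | C=C(C)[C@@H](CC1(C)C=CC(=O)C=C1)[C@@H](O[Si](C)(C)C(C)(C)C)[C@@H](O)CO | intermediate (not isolated)
13 | (2R,3R)-2-(tert-butyldimethylsilyloxy)-4-methyl-3-[(1-methyl-4-oxocyclohexa-2,5-dien-1-yl)methyl]pent-4-enal (C9 aldehyde) | C=C(C)[C@@H](CC1(C)C=CC(=O)C=C1)[C@@H](O[Si](C)(C)C(C)(C)C)C=O | intermediate
14 | (5R,7R,8R,10S)-8-(tert-butyldimethylsilyloxy)-5-methyl-7-isopropenyl-cis-decalin-3-ene-2,9-dione (H10 and 5-methyl cis) | C=C(C)[C@H]1C[C@@]2(C)[C@H](CC(=O)C=C2)C(=O)[C@@H]1O[Si](C)(C)C(C)(C)C | intermediate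
15 | (5R,7R,8R,9S,10S)-9-hydroxy analogue of 14 (axial 9-OH cis to 8-OTBS; C3=C4 enone kept) | C=C(C)[C@H]1C[C@@]2(C)[C@H](CC(=O)C=C2)[C@H](O)[C@@H]1O[Si](C)(C)C(C)(C)C | intermediate
16 | 9-O-triethylsilyl ether of 15 | C=C(C)[C@H]1C[C@@]2(C)[C@H](CC(=O)C=C2)[C@H](O[Si](CC)(CC)CC)[C@@H]1O[Si](C)(C)C(C)(C)C | intermediate
17 | C2 trimethylsilyl enol ether (C2=C3) of the 4-methyl adduct | C=C(C)[C@H]1C[C@@]2(C)[C@H](CC(O[Si](C)(C)C)=C[C@@H]2C)[C@H](O[Si](CC)(CC)CC)[C@@H]1O[Si](C)(C)C(C)(C)C | intermediate (not isolated)
18 | (4S,5R,7R,8R,9S,10S)-8-(tert-butyldimethylsilyloxy)-9-(triethylsilyloxy)-4,5-dimethyl-7-isopropenyl-cis-decalin-2-one (4- and 5-methyl cis) | C=C(C)[C@H]1C[C@@]2(C)[C@H](CC(=O)C[C@@H]2C)[C@H](O[Si](CC)(CC)CC)[C@@H]1O[Si](C)(C)C(C)(C)C | intermediate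
19 | (4S,5R,7R,8R,9S,10S)-8,9-dihydroxy-4,5-dimethyl-7-isopropenyl-cis-decalin-2-one | C=C(C)[C@H]1C[C@@]2(C)[C@H](CC(=O)C[C@@H]2C)[C@H](O)[C@@H]1O | intermediate
20 | tiglic acid, (E)-2-methylbut-2-enoic acid | OC(=O)/C(C)=C/C | starting material
21 | tigloyl chloride | ClC(=O)/C(C)=C/C | intermediate
22 | 8-O-tiglate of 19 (9-OH free) | C=C(C)[C@H]1C[C@@]2(C)[C@H](CC(=O)C[C@@H]2C)[C@H](O)[C@@H]1OC(=O)/C(C)=C/C | intermediate (not isolated)
23 | CNP0249036.2, (4S,5R,7R,8R,9S,10S)-8,9-bis[(E)-2-methylbut-2-enoyloxy]-4,5-dimethyl-7-isopropenyl-cis-decalin-2-one | C=C(C)[C@H]1C[C@@]2(C)[C@H](CC(=O)C[C@@H]2C)[C@H](OC(=O)/C(C)=C/C)[C@@H]1OC(=O)/C(C)=C/C | target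

**Step count and risks**

Total step count: 14. Longest linear sequence: 13 steps (steps 1–12 and 14); step 13 is a one-step side branch.

The three steps most likely to fail are:

1. Step 8. The hindered aliphatic Breslow intermediate may close the six-membered all-carbon ring too slowly, so that aldehyde self-condensation, epimerisation next to the aldehyde or incomplete arm selection take over. Fallback, setting out from 13: the same C9–C10 bond is formed by single-electron umpolung. SmI2 (THF, MeOH, −78 °C) should generate the C9 ketyl radical, which adds 6-exo to C10 through the same all-equatorial chair and gives the C9 carbinols, namely 15 and its (9R)-epimeric alcohol F1. Oxidation of the mixture with Dess–Martin periodinane returns to the route at 14; material that is already 15 is carried on directly.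

2. Step 11. Facial selectivity may be poor, with the methyl group entering anti to the axial C5 methyl, because the β carbon is neopentyl and both faces are encumbered. Fallback, setting out from 16: the order of C–C and C–H bond formation at C4 is reversed. The cuprate adduct is kept as its silyl enol ether, the C4-epimeric trimethylsilyl enol ether F2, and is oxidised with Pd(OAc)2 in MeCN (Saegusa–Ito) to the 4-methyl-3-en-2-one F3. Conjugate reduction with [(Ph3P)CuH]6 should then deliver hydride to C4 on the face the cuprate had preferred, which places the methyl group on the convex face; this returns to the route at 18.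

3. Step 5. The anti/Felkin ratio from the allylchromium reagent may be low, or divalent chromium may reduce the dienone. Fallback, setting out from 7: the chromium reagent is replaced by a boron reagent that reacts through a closed six-membered transition state. Borylation with B2pin2 and Pd2(dba)3 (zerovalent palladium) in THF gives the (E)-allyl pinacol boronate F4. Its uncatalysed allylboration of 8 (toluene, rt) should give the anti, Felkin adduct and returns to the route at 10.

**Further compounds**
F1 | step 8 | (5R,7R,8R,9R,10S)-9-hydroxy enone, C9 epimer of 15 | C=C(C)[C@H]1C[C@@]2(C)[C@H](CC(=O)C=C2)[C@@H](O)[C@@H]1O[Si](C)(C)C(C)(C)C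
F2 | step 11 | C4 epimer of trimethylsilyl enol ether 17 | C=C(C)[C@H]1C[C@@]2(C)[C@H](CC(O[Si](C)(C)C)=C[C@H]2C)[C@H](O[Si](CC)(CC)CC)[C@@H]1O[Si](C)(C)C(C)(C)C
F3 | step 11 | 4-methyl-3-en-2-one with 8-OTBS and 9-OTES | C=C(C)[C@H]1C[C@@]2(C)[C@H](CC(=O)C=C2C)[C@H](O[Si](CC)(CC)CC)[C@@H]1O[Si](C)(C)C(C)(C)C
F4 | step 5 | (E)-allyl pinacol boronate derived from 7 | CC1(C)OB(C/C(C)=C/CC2(C)C=CC(=O)C=C2)OC1(C)C
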